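The route rests on cutting ring A of the 2,3-dihydrobenzofuran into three two-carbon units, C3a–C4, C5–C6 and C7–C7a. The outer two are joined beforehand through O1–C2–C3, the chain that carries both stereocentres, so one ruthenium-catalysed (2+2+2) cycloaddition with a silylated pentenynol forms C3a–C7a, C4–C5 and C6–C7 and closes ring A and the dihydrofuran ring together. The precursor is an anti 1,6-diyne built by allenylzinc addition to protected syringaldehyde: a terminal alkyne at the future C3a–C4 and a pinacolboryl ynol ether on O1, in which boron marks C7 for the methoxy group and directs the propenol chain to C5.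

Key step: step 10

Assumption: in step 4 the alkynyl group is taken to play the part of the aryl group of aryl ketones, so the (R,R)-catalyst should give the (S)-carbinol; in step 8 the alkoxy-substituted sp C–H of 16 is taken to be more acidic than the alkyl-substituted one.

Step 1
Reactants: 1 syringaldehyde
Product: 2 3,5-dimethoxy-4-(triisopropylsilyloxy)benzaldehyde
Conditions: i-Pr3SiCl, imidazole, DMAP (cat.), DMF, rt
Reagents that add atoms: triisopropylsilyl chloride, CC(C)[Si](Cl)(C(C)C)C(C)C
Why: O-silylation of a phenol; the hindered silyl ether should survive alkoxide, butyllithium and carbonate and leaves with fluoride at the end, so no acid is needed once the acid-labile p-alkoxycinnamyl unit exists.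

Step 2
Reactants: 3 ethyl glycolate
Product: 4 ethyl 2-(triisopropylsilyloxy)acetate
Conditions: i-Pr3SiCl, imidazole, CH2Cl2, rt
Reagents that add atoms: triisopropylsilyl chloride, CC(C)[Si](Cl)(C(C)C)C(C)C
Why: O-silylation of a primary alcohol; the triisopropylsilyl group is chosen because it resists the 1,5 oxygen-to-oxygen silyl shift that a smaller silyl group would risk when the neighbouring potassium alkoxide is made in step 7.

Step 3
Reactants: 4 ethyl 2-(triisopropylsilyloxy)acetate; 5 lithium (trimethylsilyl)acetylide (THF solution)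
Product: 7 1-(triisopropylsilyloxy)-4-(trimethylsilyl)but-3-yn-2-one, via lithium alkynyltrifluoroborate 6 (not isolated)
Conditions: 5, BF3·OEt2, THF, −78 °C; then 4, −78 °C
Reagents that add atoms: none
Why: Acylation of a BF3-activated lithium acetylide by an ester (Yamaguchi-type ynone synthesis), in which the boron-bound tetrahedral adduct persists until work-up and so prevents a second addition.

Step 4
Reactants: 7 1-(triisopropylsilyloxy)-4-(trimethylsilyl)but-3-yn-2-one
Product: 8 (S)-1-(triisopropylsilyloxy)-4-(trimethylsilyl)but-3-yn-2-ol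
Conditions: RuCl[(R,R)-TsDPEN](p-cymene) (1 mol%), i-PrOH, rt
Reagents that add atoms: none
Why: Noyori–Ikariya asymmetric transfer hydrogenation of an ynone, in which the chiral diamine complex delivers hydride to the carbonyl face fixed by the alkynyl π-group and thereby sets the carbinol centre as S.

Step 5
Reactants: 8 (S)-1-(triisopropylsilyloxy)-4-(trimethylsilyl)but-3-yn-2-ol
Product: 9 (S)-1-(triisopropylsilyloxy)-4-(trimethylsilyl)but-3-yn-2-yl methanesulfonate
Conditions: MsCl, Et3N, CH2Cl2, −78 → −20 °C; used crude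
Reagents that add atoms: methanesulfonyl chloride, CS(=O)(=O)Cl
Why: O-sulfonylation with retention at carbon, which installs the leaving group for the anti SN2′ oxidative addition of the next step.

Step 6
Reactants: 2 3,5-dimethoxy-4-(triisopropylsilyloxy)benzaldehyde; 9 (S)-propargylic mesylate
Product: 11 (1S,2R)-1-[3,5-dimethoxy-4-(triisopropylsilyloxy)phenyl]-2-[(triisopropylsilyloxy)methyl]-4-(trimethylsilyl)but-3-yn-1-ol (anti), via allenylzinc 10 (not isolated)
Conditions: Pd(OAc)2 (5 mol%), PPh3 (5 mol%), Et2Zn (3 equiv), THF, −78 → −20 °C; chromatography to remove any syn isomer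
Reagents that add atoms: none
Why: Marshall propargylation: zerovalent palladium displaces the mesylate anti (SN2′), Et2Zn transmetalates to the allenylzinc 10, and 10 adds to the aldehyde through a cyclic SE2′ transition state, so the configuration of 9 is relayed with overall inversion to C2 (R, the future C3) while the aryl group lies anti to the silyloxymethyl group and sets C1 as S (the future C2).

Step 7
Reactants: 11 anti homopropargylic alcohol; 12 trichloroethylene
Product: 16 ethynyl ether of (1S,2R)-1-[3,5-dimethoxy-4-(triisopropylsilyloxy)phenyl]-2-[(triisopropylsilyloxy)methyl]but-3-yn-1-ol, via dichlorovinyl ether 13 (not isolated), via lithium alkoxyacetylide 14 (not isolated), via C-silyl ynol ether 15 (not isolated)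
Conditions: KH, THF, 0 °C; Cl2C=CHCl, −50 °C → rt; n-BuLi (2.5 equiv), −78 → −40 °C; MeOH, K2CO3 (cat.), 0 °C; kept cold, purified on Et3N-deactivated silica
Reagents that add atoms: none
Why: One-pot ynol ether synthesis from an alcohol: the potassium alkoxide adds to dichloroacetylene formed in situ, n-BuLi turns the dichlorovinyl ether 13 into the acetylide 14 by elimination and chlorine–lithium exchange, and the methanolic methoxide of the quench then removes the C–SiMe3 group that shielded the C3 alkyne from alkoxide and butyllithium, all without breaking a bond at either stereocentre.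

Step 8
Reactants: 16 bis-terminal diyne; 17 2-isopropoxy-4,4,5,5-tetramethyl-1,3,2-dioxaborolane
Product: 20 2-(4,4,5,5-tetramethyl-1,3,2-dioxaborolan-2-yl)ethynyl ether of (1S,2R)-1-[3,5-dimethoxy-4-(triisopropylsilyloxy)phenyl]-2-[(triisopropylsilyloxy)methyl]but-3-yn-1-ol (anti diyne), via lithium acetylide 18 (not isolated), via lithium borate 19 (not isolated)
Conditions: LiN(SiMe3)2 (1.0 equiv), THF, −78 °C; 17, −78 °C; HCl·Et2O (1.05 equiv), −78 → 0 °C; filtered cold and used at once
Reagents that add atoms: none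
Why: C-Borylation of a lithium acetylide (borate formation, then anhydrous acid): with one equivalent of amide base the lithium should settle on the alkoxyethynyl carbon, the more acidic sp C–H because oxygen sits on the triple bond, so boron goes to the future C7 and the C3 alkyne stays terminal, and anhydrous HCl frees the boronate without the basic protic medium that cleaves alkynyl–boron bonds.

Step 9
Reactants: 21 (E)-pent-2-en-4-yn-1-ol
Product: 22 (E)-tert-butyldimethyl(pent-2-en-4-yn-1-yloxy)silane
Conditions: t-BuMe2SiCl, imidazole, CH2Cl2, 0 °C → rt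
Reagents that add atoms: tert-butyldimethylsilyl chloride, CC(C)(C)[Si](C)(C)Cl
Why: O-silylation of the primary allylic alcohol, which keeps the hydroxyl group off the ruthenium catalyst and lets it be freed in the common fluoride step.

Step 10
Reactants: 20 anti boryl ynol ether diyne; 22 (E)-tert-butyldimethyl(pent-2-en-4-yn-1-yloxy)silane
Product: 23 (2S,3R)-2-[3,5-dimethoxy-4-(triisopropylsilyloxy)phenyl]-3-[(triisopropylsilyloxy)methyl]-5-[(E)-3-(tert-butyldimethylsilyloxy)prop-1-enyl]-7-(4,4,5,5-tetramethyl-1,3,2-dioxaborolan-2-yl)-2,3-dihydrobenzofuran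
Conditions: Cp*RuCl(cod) (10 mol%), 22 (3 equiv), ClCH2CH2Cl, rt, slow addition of 20
Reagents that add atoms: none
Why: Proposed new method: the two tethered alkynes of 20 should couple oxidatively on the Cp*RuCl fragment to a ruthenacyclopentadiene (bond C3a–C7a), the alkyne of 22 should insert, and reductive elimination should release the arene (bonds C4–C5 and C6–C7). The closest known reaction type is the ruthenium- or rhodium-catalysed (2+2+2) cycloaddition of 1,6-diynes with monoalkynes, including diynes tethered through an ynamide nitrogen or through the oxygen of an aryl alkynyl ether and diynes with a boryl terminus; an alkyl ynol ether tether that also carries boron is new. The dihydrofuran ring closes in the oxidative cyclisation, as the five-membered ring annulated to the metallacycle across the O1–C2–C3 tether, and ring A closes by alkyne insertion followed by carbon–carbon reductive elimination. No stereocentre is created: C2 and C3 sit on the tether, belong to no reacting sp carbon, and should pass through unchanged at room temperature. The step needs regioselective insertion, which the pinacolboryl group on C7 should secure, because the substituted carbon of 22 bonds to the unhindered C4 terminus and so places the chain at C5, meta to boron. It also needs cross-selectivity over self-cyclisation of 20 and survival of the heat-sensitive benzylic alkynyl ether, which slow addition of 20 to an excess of 22 and working at room temperature are meant to provide.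

Step 11
Reactants: 23 7-boryl dihydrobenzofuran
Product: 24 (2S,3R)-2-[3,5-dimethoxy-4-(triisopropylsilyloxy)phenyl]-3-[(triisopropylsilyloxy)methyl]-5-[(E)-3-(tert-butyldimethylsilyloxy)prop-1-enyl]-2,3-dihydrobenzofuran-7-ol
Conditions: NaBO3·4H2O, THF–H2O (1:1), rt
Reagents that add atoms: sodium perborate tetrahydrate, [Na+].[O-]B1OO1.O.O.O.O
Why: Oxidation of an arylboronate to a phenol (aryl shift from boron to oxygen in the peroxoborate, then hydrolysis), mild enough to leave the silyl ethers and the styrene untouched.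

Step 12
Reactants: 24 7-hydroxy dihydrobenzofuran
Product: 25 (2S,3R)-2-[3,5-dimethoxy-4-(triisopropylsilyloxy)phenyl]-3-[(triisopropylsilyloxy)methyl]-5-[(E)-3-(tert-butyldimethylsilyloxy)prop-1-enyl]-7-methoxy-2,3-dihydrobenzofuran
Conditions: MeI, K2CO3, acetone, rt
Reagents that add atoms: iodomethane, CI
Why: Williamson O-methylation of the only free phenol, the syringyl oxygen being still silylated so that the two phenolic oxygens stay distinct.

Step 13
Reactants: 25 fully silylated 7-methoxy dihydrobenzofuran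
Product: 26 (2S,3R)-2-(4-hydroxy-3,5-dimethoxyphenyl)-3-(hydroxymethyl)-5-[(E)-3-hydroxyprop-1-enyl]-7-methoxy-2,3-dihydrobenzofuran (CNP0191372.1)
Conditions: Bu4NF (5 equiv), AcOH (5 equiv), THF, 0 °C → rt
Reagents that add atoms: none
Why: Fluoride-induced cleavage of all three silyl ethers in one buffered operation, which avoids the acid that would ionise the p-alkoxycinnamyl alcohol or the benzylic C2–O1 bond.

Compound list
1 | syringaldehyde (4-hydroxy-3,5-dimethoxybenzaldehyde) | COc1cc(C=O)cc(OC)c1O | starting material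
2 | 3,5-dimethoxy-4-(triisopropylsilyloxy)benzaldehyde | COc1cc(C=O)cc(OC)c1O[Si](C(C)C)(C(C)C)C(C)C | intermediate
3 | ethyl glycolate | CCOC(=O)CO | starting material
4 | ethyl 2-(triisopropylsilyloxy)acetate | CCOC(=O)CO[Si](C(C)C)(C(C)C)C(C)C | intermediate
5 | lithium (trimethylsilyl)acetylide | [Li]C#C[Si](C)(C)C | starting material
6 | lithium trifluoro[(trimethylsilyl)ethynyl]borate | [Li+].C[Si](C)(C)C#C[B-](F)(F)F | intermediate
7 | 1-(triisopropylsilyloxy)-4-(trimethylsilyl)but-3-yn-2-one | C[Si](C)(C)C#CC(=O)CO[Si](C(C)C)(C(C)C)C(C)C | intermediate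
8 | (S)-1-(triisopropylsilyloxy)-4-(trimethylsilyl)but-3-yn-2-ol | C[Si](C)(C)C#C[C@H](O)CO[Si](C(C)C)(C(C)C)C(C)C | intermediate
9 | (S)-1-(triisopropylsilyloxy)-4-(trimethylsilyl)but-3-yn-2-yl methanesulfonate | C[Si](C)(C)C#C[C@H](OS(C)(=O)=O)CO[Si](C(C)C)(C(C)C)C(C)C | intermediate
10 | ethyl[(aS)-4-(triisopropylsilyloxy)-1-(trimethylsilyl)buta-1,2-dien-1-yl]zinc | CC[Zn]C([Si](C)(C)C)=[C@@]=C([H])CO[Si](C(C)C)(C(C)C)C(C)C | intermediate
11 | (1S,2R)-1-[3,5-dimethoxy-4-(triisopropylsilyloxy)phenyl]-2-[(triisopropylsilyloxy)methyl]-4-(trimethylsilyl)but-3-yn-1-ol | COc1cc(cc(OC)c1O[Si](C(C)C)(C(C)C)C(C)C)[C@@H](O)[C@@H](CO[Si](C(C)C)(C(C)C)C(C)C)C#C[Si](C)(C)C | intermediate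
12 | trichloroethylene | ClC=C(Cl)Cl | starting material
13 | (E)-1,2-dichlorovinyl ether of 11 | COc1cc(cc(OC)c1O[Si](C(C)C)(C(C)C)C(C)C)[C@@H](O/C(Cl)=C\Cl)[C@@H](CO[Si](C(C)C)(C(C)C)C(C)C)C#C[Si](C)(C)C | intermediate
14 | 2-lithioethynyl ether of 11 | COc1cc(cc(OC)c1O[Si](C(C)C)(C(C)C)C(C)C)[C@@H](OC#C[Li])[C@@H](CO[Si](C(C)C)(C(C)C)C(C)C)C#C[Si](C)(C)C | intermediate
15 | ethynyl ether of 11 (C3 alkyne still C-silylated) | COc1cc(cc(OC)c1O[Si](C(C)C)(C(C)C)C(C)C)[C@@H](OC#C)[C@@H](CO[Si](C(C)C)(C(C)C)C(C)C)C#C[Si](C)(C)C | intermediate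
16 | ethynyl ether of (1S,2R)-1-[3,5-dimethoxy-4-(triisopropylsilyloxy)phenyl]-2-[(triisopropylsilyloxy)methyl]but-3-yn-1-ol | COc1cc(cc(OC)c1O[Si](C(C)C)(C(C)C)C(C)C)[C@@H](OC#C)[C@@H](CO[Si](C(C)C)(C(C)C)C(C)C)C#C | intermediate
17 | 2-isopropoxy-4,4,5,5-tetramethyl-1,3,2-dioxaborolane | CC(C)OB1OC(C)(C)C(C)(C)O1 | starting material
18 | 16 lithiated at the alkoxyethynyl carbon | COc1cc(cc(OC)c1O[Si](C(C)C)(C(C)C)C(C)C)[C@@H](OC#C[Li])[C@@H](CO[Si](C(C)C)(C(C)C)C(C)C)C#C | intermediate
19 | lithium isopropoxy(pinacolato)borate formed from 18 and 17 | [Li+].COc1cc(cc(OC)c1O[Si](C(C)C)(C(C)C)C(C)C)[C@@H](OC#C[B-]1(OC(C)C)OC(C)(C)C(C)(C)O1)[C@@H](CO[Si](C(C)C)(C(C)C)C(C)C)C#C | intermediate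
20 | 2-(4,4,5,5-tetramethyl-1,3,2-dioxaborolan-2-yl)ethynyl ether of (1S,2R)-1-[3,5-dimethoxy-4-(triisopropylsilyloxy)phenyl]-2-[(triisopropylsilyloxy)methyl]but-3-yn-1-ol | COc1cc(cc(OC)c1O[Si](C(C)C)(C(C)C)C(C)C)[C@@H](OC#CB1OC(C)(C)C(C)(C)O1)[C@@H](CO[Si](C(C)C)(C(C)C)C(C)C)C#C | intermediate
21 | (E)-pent-2-en-4-yn-1-ol | C#C/C=C/CO | starting material
22 | (E)-tert-butyldimethyl(pent-2-en-4-yn-1-yloxy)silane | C#C/C=C/CO[Si](C)(C)C(C)(C)C | intermediate
23 | (2S,3R)-2-[3,5-dimethoxy-4-(triisopropylsilyloxy)phenyl]-3-[(triisopropylsilyloxy)methyl]-5-[(E)-3-(tert-butyldimethylsilyloxy)prop-1-enyl]-7-(4,4,5,5-tetramethyl-1,3,2-dioxaborolan-2-yl)-2,3-dihydrobenzofuran | COc1cc(cc(OC)c1O[Si](C(C)C)(C(C)C)C(C)C)[C@H]2Oc3c(B4OC(C)(C)C(C)(C)O4)cc(/C=C/CO[Si](C)(C)C(C)(C)C)cc3[C@@H]2CO[Si](C(C)C)(C(C)C)C(C)C | intermediate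
24 | (2S,3R)-2-[3,5-dimethoxy-4-(triisopropylsilyloxy)phenyl]-3-[(triisopropylsilyloxy)methyl]-5-[(E)-3-(tert-butyldimethylsilyloxy)prop-1-enyl]-2,3-dihydrobenzofuran-7-ol | COc1cc(cc(OC)c1O[Si](C(C)C)(C(C)C)C(C)C)[C@H]2Oc3c(O)cc(/C=C/CO[Si](C)(C)C(C)(C)C)cc3[C@@H]2CO[Si](C(C)C)(C(C)C)C(C)C | intermediate
25 | (2S,3R)-2-[3,5-dimethoxy-4-(triisopropylsilyloxy)phenyl]-3-[(triisopropylsilyloxy)methyl]-5-[(E)-3-(tert-butyldimethylsilyloxy)prop-1-enyl]-7-methoxy-2,3-dihydrobenzofuran | COc1cc(cc(OC)c1O[Si](C(C)C)(C(C)C)C(C)C)[C@H]2Oc3c(OC)cc(/C=C/CO[Si](C)(C)C(C)(C)C)cc3[C@@H]2CO[Si](C(C)C)(C(C)C)C(C)C | intermediate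
26 | (2S,3R)-2-(4-hydroxy-3,5-dimethoxyphenyl)-3-(hydroxymethyl)-5-[(E)-3-hydroxyprop-1-enyl]-7-methoxy-2,3-dihydrobenzofuran | COc1cc([C@H]2Oc3c(OC)cc(/C=C/CO)cc3[C@@H]2CO)cc(OC)c1O | target

Total step count: 13.
Longest linear sequence: 11 steps (3 → 4 → 7 → 8 → 9 → 11 → 16 → 20 → 23 → 24 → 26 by way of 25; steps 2 to 8 and 10 to 13).

Steps most likely to fail

Step 10 (the new method). What may go wrong:
- self-cyclotrimerisation or oligomerisation of the diyne instead of cross-cycloaddition;
- sigmatropic rearrangement or metal-induced cleavage of the benzylic alkynyl ether before the metallacycle forms;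
- loss of boron from the alkyne;
- insertion of the pentenyne in the opposite sense, which would put the chain at C6.

Fallback, known reactions only, sets out from 2 and comes back at 26. NaBH4 in MeOH reduces 2 to [3,5-dimethoxy-4-(triisopropylsilyloxy)phenyl]methanol F1. Mitsunobu etherification (PPh3, diisopropyl azodicarboxylate) with commercial 5-iodovanillin gives 3-iodo-5-methoxy-4-{[3,5-dimethoxy-4-(triisopropylsilyloxy)phenyl]methoxy}benzaldehyde F2. Palladium-catalysed coupling of the aryl iodide with ethyl diazoacetate (Pd(PPh3)4, Et3N, Bu4NBr, MeCN) gives the ethyl aryldiazoacetate F3. Intramolecular carbenoid insertion into the benzylic C–H bond, catalysed by the divalent-rhodium carboxylate Rh2(S-PTTL)4 or its mirror image (whichever delivers 2S), gives the cis ethyl 2-aryl-5-formyl-7-methoxy-2,3-dihydrobenzofuran-3-carboxylate F4. Horner–Wadsworth–Emmons olefination with triethyl phosphonoacetate and NaH, then NaOEt in EtOH to epimerise C3, gives the trans diester F5. i-Bu2AlH reduces both esters to the silyl-protected diol F6, and Bu4NF frees the phenol to give 26.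

Step 8. What may go wrong: incomplete discrimination between the two sp C–H sites, so that boron ends at the C3 alkyne or at both termini, and loss of boron from the ynol ether during work-up.

Fallback, sets out from 11 and comes back at 20. Step 7 is run with a cold quench (aqueous NH4Cl at −78 °C) in place of methanolic carbonate, so that the silyl-capped ynol ether 15 is isolated with a single acidic sp C–H. n-BuLi, then 17, then HCl·Et2O give the C-silylated boryl diyne F7. The C–SiMe3 group is then removed with Bu4NF (1 equiv) in THF at −78 °C and a pH 7 buffer quench, giving 20. This last operation is the weak point of the fallback: the C–Si cleavage must outrun fluoride attack on boron and on the aryl silyl ether, which is why protection ranks second to acidity control.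

Step 6. What may go wrong: erosion of the anti preference with an aromatic aldehyde, β-elimination of the silyloxy group from the propargylzinc isomer of the reagent, and ethyl transfer or reduction of the aldehyde by the zinc reagent.

Fallback, sets out from 8 and comes back at 11. Methyl chloroformate and pyridine convert 8 into the (S)-propargylic methyl carbonate F8. CuCl, NaOt-Bu, Xantphos and B2pin2 in THF effect anti SN2′ borylation with centre-to-axis chirality transfer to the (aR)-allenylboronate F9. F9 adds to 2 in toluene at rt to 40 °C through a closed six-membered transition state, without palladium or zinc and without a metal isomer that can expel the silyloxy group. Mild hydrolysis of the resulting borate gives 11 with the same relay of configuration as in step 6.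

Further compounds
F1 | step 10 | [3,5-dimethoxy-4-(triisopropylsilyloxy)phenyl]methanol | COc1cc(CO)cc(OC)c1O[Si](C(C)C)(C(C)C)C(C)C
F2 | step 10 | 3-iodo-5-methoxy-4-{[3,5-dimethoxy-4-(triisopropylsilyloxy)phenyl]methoxy}benzaldehyde | COc1cc(COc2c(I)cc(C=O)cc2OC)cc(OC)c1O[Si](C(C)C)(C(C)C)C(C)C
F3 | step 10 | ethyl 2-diazo-2-(5-formyl-3-methoxy-2-{[3,5-dimethoxy-4-(triisopropylsilyloxy)phenyl]methoxy}phenyl)acetate | CCOC(=O)C(=[N+]=[N-])c1cc(C=O)cc(OC)c1OCc1cc(OC)c(O[Si](C(C)C)(C(C)C)C(C)C)c(OC)c1
F4 | step 10 | ethyl (2S,3R)-2-[3,5-dimethoxy-4-(triisopropylsilyloxy)phenyl]-5-formyl-7-methoxy-2,3-dihydrobenzofuran-3-carboxylate (cis) | COc1cc([C@H]2Oc3c(OC)cc(C=O)cc3[C@H]2C(=O)OCC)cc(OC)c1O[Si](C(C)C)(C(C)C)C(C)C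
F5 | step 10 | ethyl (2S,3S)-2-[3,5-dimethoxy-4-(triisopropylsilyloxy)phenyl]-5-[(E)-3-ethoxy-3-oxoprop-1-enyl]-7-methoxy-2,3-dihydrobenzofuran-3-carboxylate (trans) | COc1cc([C@H]2Oc3c(OC)cc(/C=C/C(=O)OCC)cc3[C@@H]2C(=O)OCC)cc(OC)c1O[Si](C(C)C)(C(C)C)C(C)C
F6 | step 10 | (2S,3R)-2-[3,5-dimethoxy-4-(triisopropylsilyloxy)phenyl]-3-(hydroxymethyl)-5-[(E)-3-hydroxyprop-1-enyl]-7-methoxy-2,3-dihydrobenzofuran | COc1cc([C@H]2Oc3c(OC)cc(/C=C/CO)cc3[C@@H]2CO)cc(OC)c1O[Si](C(C)C)(C(C)C)C(C)C
F7 | step 8 | 2-(4,4,5,5-tetramethyl-1,3,2-dioxaborolan-2-yl)ethynyl ether of 11 (C3 alkyne C-silylated) | COc1cc(cc(OC)c1O[Si](C(C)C)(C(C)C)C(C)C)[C@@H](OC#CB1OC(C)(C)C(C)(C)O1)[C@@H](CO[Si](C(C)C)(C(C)C)C(C)C)C#C[Si](C)(C)C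
F8 | step 6 | methyl (S)-1-(triisopropylsilyloxy)-4-(trimethylsilyl)but-3-yn-2-yl carbonate | C[Si](C)(C)C#C[C@H](OC(=O)OC)CO[Si](C(C)C)(C(C)C)C(C)C
F9 | step 6 | (aR)-2-[4-(triisopropylsilyloxy)-1-(trimethylsilyl)buta-1,2-dien-1-yl]-4,4,5,5-tetramethyl-1,3,2-dioxaborolane | CC1(C)OB(OC1(C)C)C([Si](C)(C)C)=[C@@]=C([H])CO[Si](C(C)C)(C(C)C)C(C)C
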